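## Retrosynthetic overview
1. The target quinone comes from its hydroquinone by mild dehydrogenation. The hydroquinone comes from a cis-pterocarpan-4,8-diol in which the later quinone oxygen O2' is tied to C4. Benzylic C–O hydrogenolysis opens this tie without touching C3.
2. The cis-pterocarpan comes from 3-(2-hydroxy-3,4-dimethoxyphenoxy)propanal and 2,3-dimethoxy-1,4-benzoquinone. Three bonds are made in one pot: C3–C1' (enamine α-arylation, sets C3), C4–O2' (lactol) and C4–C4a (Friedel–Crafts).
3. The aldehyde comes from 3,4-dimethoxyphenol and 3-bromo-1,1-dimethoxypropane (O1–C2 bond). The 8-OH is added by directed ortho-lithiation, borylation and oxidation. The quinone comes from 2,3-dimethoxyphenol and O2.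
4. Ring order: rings A and B come from the two phenols. The dihydrofuran ring and ring C (dihydropyran) form together in the key step. The dihydrofuran ring is opened again in the last step.

Assumption: the [C@H] centre of the given SMILES is C3 of the chroman and has the S configuration (priorities C2 > quinone carbon > C4 > H).

## Route

Step 1
Reactants: 1 3,4-dimethoxyphenol; 2 3-bromo-1,1-dimethoxypropane
Product: 3 4-(3,3-dimethoxypropoxy)-1,2-dimethoxybenzene
Conditions: K2CO3 (1.5 equiv), DMF, 70 °C
Reagents that add atoms: none
Why: Williamson ether synthesis, in which the phenoxide of 1 displaces the primary bromide of 2 (SN2) and the acetal is inert to base.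

Step 2
Reactants: 3 4-(3,3-dimethoxypropoxy)-1,2-dimethoxybenzene
Product: 6 6-(3,3-dimethoxypropoxy)-2,3-dimethoxyphenol, via aryllithium 4 (not isolated), via lithium aryltrimethoxyborate 5 (not isolated)
Conditions: n-BuLi (1.2 equiv), THF, 0 °C to rt; B(OMe)3 (1.5 equiv), −78 °C to rt; 30% H2O2, 2 M NaOH, 0 °C; NH4Cl work-up
Reagents that add atoms: hydrogen peroxide, OO (the phenol oxygen of 6); n-butyllithium, [Li]CCCC, and trimethyl borate, COB(OC)OC, leave atoms only in 4 and 5
Why: Directed ortho-metalation, borylation and oxidation, in which the C–H flanked by two alkoxy groups (as in 1,2,4-trimethoxybenzene) is by far the most acidic, so lithiation, borate formation and the peroxide-induced 1,2-aryl shift place the future 8-OH regioselectively while the acetal tolerates all three basic stages.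

Step 3
Reactants: 6 6-(3,3-dimethoxypropoxy)-2,3-dimethoxyphenol
Product: 7 3-(2-hydroxy-3,4-dimethoxyphenoxy)propanal
Conditions: 1 M aq. HCl/THF 1:3, 0 °C to rt, 1–2 h; NaHCO3 quench; short silica plug, used at once
Reagents that add atoms: water, O
Why: Acid-catalysed acetal hydrolysis in a water-rich medium at low temperature frees the aldehyde faster than the arene can attack the oxocarbenium ion or the aryloxide can be eliminated.

Step 4
Reactants: 8 2,3-dimethoxyphenol
Product: 9 2,3-dimethoxy-1,4-benzoquinone
Conditions: Co(salen) (5 mol%), O2 (1 atm), DMF, rt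
Reagents that add atoms: dioxygen, O=O
Why: Cobalt-salen catalysed aerobic oxidation of a para-unsubstituted phenol, in which the phenoxyl radical is oxygenated at the free para position, gives the p-quinone with water as the only by-product.

Step 5 (key step)
Reactants: 7 3-(2-hydroxy-3,4-dimethoxyphenoxy)propanal (1.1 equiv); 9 2,3-dimethoxy-1,4-benzoquinone (1.0 equiv)
Product: 11 (6aS,11aS)-2,3,9,10-tetramethoxy-6a,11a-dihydro-6H-[1]benzofuro[3,2-c]chromene-4,8-diol, via (3S)-lactol 10 (not isolated)
Conditions: (S)-2-[diphenyl(trimethylsilyloxy)methyl]pyrrolidine (10 mol%), EtOH/H2O 9:1, 0 °C, 16 h; solvent stripped (toluene azeotrope), same flask: CH2Cl2 (0.01 M), 4 Å MS, BF3·OEt2 (50 mol%), −40 to 0 °C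
Reagents that add atoms: none
Why: Proposed new method: the Jørgensen–Hayashi catalyst turns 7 into its E-enamine, whose face away from the CPh2OTMS group adds to C5 of 9 (closest known type: organocatalytic enantioselective α-arylation of aldehydes with quinones) and fixes C3 as S; aromatisation and capture of the aldehyde by the new ortho-OH give lactol 10, which locks the labile α-aryl aldehyde; BF3·OEt2 then ionises the lactol (or activates its open aldehyde form) and the ring A carbon ortho to O1 and para to the 7-OMe closes ring C by intramolecular Friedel–Crafts hydroxyalkylation; the benzylic C4 cation is recaptured by the 2'-OH as in the classical acid cyclisation of 2'-hydroxyisoflavan-4-ols to pterocarpans, so C11a follows C6a because only the cis fusion is possible.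

Step 6
Reactants: 11 (6aS,11aS)-2,3,9,10-tetramethoxy-6a,11a-dihydro-6H-[1]benzofuro[3,2-c]chromene-4,8-diol
Product: 13 2,3-dimethoxy-5-[(3S)-8-hydroxy-6,7-dimethoxy-3,4-dihydro-2H-chromen-3-yl]cyclohexa-2,5-diene-1,4-dione, via (3S)-hydroquinone 12 (not isolated)
Conditions: H2 (1 atm), 10% Pd/C, EtOAc/AcOH 4:1, rt; filtered under Ar; DDQ (1.0 equiv), 0 °C, 10 min
Reagents that add atoms: none
Why: Hydrogenolysis of the para-alkoxy-activated benzylic C11a–O bond of pterocarpans to 2'-hydroxyisoflavans is classical and leaves C6a (= C3) untouched, and exactly one equivalent of DDQ dehydrogenates the electron-rich hydroquinone much faster than it attacks the single ring A phenol (hydroquinone-to-quinone oxidation under non-basic conditions, so C3 is not scrambled).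

## Compound list
1 | 3,4-dimethoxyphenol | COc1ccc(O)cc1OC | starting material
2 | 3-bromo-1,1-dimethoxypropane | COC(CCBr)OC | starting material
3 | 4-(3,3-dimethoxypropoxy)-1,2-dimethoxybenzene | COC(CCOc1ccc(OC)c(OC)c1)OC | intermediate
4 | [6-(3,3-dimethoxypropoxy)-2,3-dimethoxyphenyl]lithium | [Li]c1c(OC)c(OC)ccc1OCCC(OC)OC | intermediate
5 | lithium [6-(3,3-dimethoxypropoxy)-2,3-dimethoxyphenyl]trimethoxyborate | [Li+].CO[B-](OC)(OC)c1c(OC)c(OC)ccc1OCCC(OC)OC | intermediate
6 | 6-(3,3-dimethoxypropoxy)-2,3-dimethoxyphenol | COC(CCOc1ccc(OC)c(OC)c1O)OC | intermediate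
7 | 3-(2-hydroxy-3,4-dimethoxyphenoxy)propanal | O=CCCOc1ccc(OC)c(OC)c1O | intermediate
8 | 2,3-dimethoxyphenol | COc1cccc(O)c1OC | starting material
9 | 2,3-dimethoxy-1,4-benzoquinone | COC1=C(OC)C(=O)C=CC1=O | intermediate
10 | (3S)-3-[(2-hydroxy-3,4-dimethoxyphenoxy)methyl]-6,7-dimethoxy-2,3-dihydro-1-benzofuran-2,5-diol (anomer mixture at C2) | COc1c(OC)c(O)cc2c1OC(O)[C@@H]2COc1ccc(OC)c(OC)c1O | intermediate
11 | (6aS,11aS)-2,3,9,10-tetramethoxy-6a,11a-dihydro-6H-[1]benzofuro[3,2-c]chromene-4,8-diol (cis-pterocarpan) | COc1c(OC)c(O)cc2c1O[C@@H]1c3cc(OC)c(OC)c(O)c3OC[C@H]21 | intermediate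
12 | (3S)-3-(2,5-dihydroxy-3,4-dimethoxyphenyl)-6,7-dimethoxy-3,4-dihydro-2H-chromen-8-ol | COc1c(OC)c(O)c([C@H]2COc3c(cc(OC)c(OC)c3O)C2)cc1O | intermediate
13 | 2,3-dimethoxy-5-[(3S)-8-hydroxy-6,7-dimethoxy-3,4-dihydro-2H-chromen-3-yl]cyclohexa-2,5-diene-1,4-dione | COC1=C(OC)C(=O)C([C@H]2COc3c(cc(OC)c(OC)c3O)C2)=CC1=O | target

## Step count and risks
Total steps: 6. Longest linear sequence: 5 (steps 1, 2, 3, 5, 6).

**Step 5.** Three things can go wrong:
- the enamine of 7 loses the aryloxide (retro-oxa-Michael);
- lactol 10 dehydrates to the achiral 3-substituted benzofuran before ring A attacks;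
- 10 partly enolises under the Lewis acid.

The fallback sets out from 7 (with 9) and comes back at 11. It closes ring C first and brings in the stereocentres afterwards. Catalytic p-TsOH in toluene at 60 °C converts 7, by Friedel–Crafts hydroxyalkylation and loss of water, into 6,7-dimethoxy-2H-chromen-8-ol F1. The styrene-like C3=C4 bond of F1 is then joined to quinone 9 in a formal [3+2] cycloaddition. This is promoted by the chiral titanium TADDOLate made from TiCl4, Ti(OiPr)4 and TADDOL (tetravalent titanium, CH2Cl2, −78 °C). C3 attacks C5 of the chelated quinone, and the quinone oxygen captures the ring-A-stabilised C4 cation to give 11. The TADDOL antipode is chosen for the (6aS,11aS) series.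

**Step 3.** The very electron-rich ring A may attack the oxocarbenium ion to give a 4-methoxychroman or a chromene. The β-aryloxy aldehyde may also eliminate under acid. The fallback sets out from 1 and comes back at 7. It reveals the aldehyde by oxidation in place of acid hydrolysis.
- Compound 1 is alkylated with 3-bromopropan-1-ol (K2CO3, DMF) to 3-(3,4-dimethoxyphenoxy)propan-1-ol F2.
- The lithium alkoxide of F2 is lithiated at the same doubly activated position (n-BuLi, 2.2 equiv). B(OMe)3 and then H2O2/NaOH give 6-(3-hydroxypropoxy)-2,3-dimethoxyphenol F3.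
- A Swern oxidation (oxalyl chloride, DMSO, iPr2NEt, −78 °C, cold quench) gives 7. Both positions ortho to the phenol are blocked against thiomethylation.

**Step 6.** The hydrogenolysis may be slow on the hindered, phenol-rich substrate. Hydroquinone 12 is air-sensitive, and an excess of oxidant would attack ring A. The fallback sets out from 11 and comes back at 12. It replaces surface hydrogenolysis by ionic reduction with Et3SiH (3 equiv) and TFA in CH2Cl2 at −78 to −40 °C. The C11a–O bond ionises to the ring-A-stabilised C4 cation, which is captured by hydride. The low temperature keeps loss of the C3 proton, and with it racemisation through the isoflav-3-ene, slower than hydride capture. The crude 12 is then oxidised as in the route. New compounds on this way: none F0.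

## Further compounds
F1 | step 5 | 6,7-dimethoxy-2H-chromen-8-ol | COc1cc2C=CCOc2c(O)c1OC
F2 | step 3 | 3-(3,4-dimethoxyphenoxy)propan-1-ol | COc1ccc(OCCCO)cc1OC
F3 | step 3 | 6-(3-hydroxypropoxy)-2,3-dimethoxyphenol | COc1ccc(OCCCO)c(O)c1OC
F0 | step 6 | none | none
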